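## Retrosynthetic overview
- The (R)-lactol comes from lipase deacylation of a configurationally stable (R)-O-acyl lactol. That ester is set by acylative dynamic kinetic resolution of the freely racemising lactol.
- Ring C, the seven-membered depsidone lactone, is closed last by carbodiimide lactonisation of a diaryl-ether seco acid.
- Rings B and D are built together in one operation. A 4-aryloxy-1,3-bis(silyloxy)diene and a 4,4-diethoxybut-2-ynoate undergo Diels–Alder cycloaromatisation, followed by an acid quench. The tetra-ortho-substituted diaryl ether C–O bond is never made by arylation, because it begins as an alkyl aryl ether.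
- The diene comes from SN2 of the ring A phenol on a γ-bromo-α-methylacetoacetate. Ring A is bought as an orsellinate and needs only O-methylation and ortho-hydroxymethylation.
- Ring order: A (purchased), then B + D (one operation), then C.

Assumption: the lactol carbon is a hemiacylal that can racemise through the open formyl acid, so it is fixed as an O-acyl derivative and freed only in the last, base-free step. The sense of induction of the catalyst is not assigned in advance and must be determined on the crystalline ester; both catalyst enantiomers are equally available.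

## Route

**Step 1**
Reactants: 1 methyl 2,4-dihydroxy-6-methylbenzoate (methyl orsellinate)
Product: 2 methyl 2-hydroxy-4-methoxy-6-methylbenzoate
Conditions: MeI (1.05 equiv), K2CO3 (1.1 equiv), acetone, reflux
Reagents that add atoms: iodomethane, CI
Why: Williamson O-methylation, in which the 2-OH is tied up in a hydrogen bond to the ester carbonyl so one equivalent of MeI alkylates only the free and more acidic 4-OH.

**Step 2**
Reactants: 2 methyl 2-hydroxy-4-methoxy-6-methylbenzoate
Product: 4 methyl 2-hydroxy-3-(hydroxymethyl)-4-methoxy-6-methylbenzoate, via benzodioxaborinine 3 (not isolated)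
Conditions: PhB(OH)2 (1.2 equiv), (CH2O)n, EtCO2H (cat.), PhMe, reflux, Dean–Stark; then propane-1,3-diol, rt
Reagents that add atoms: paraformaldehyde as formaldehyde, C=O
Why: Nagata ortho-hydroxymethylation, in which the aryloxy(phenyl)boron hemiformal delivers CH2O intramolecularly to C3, the only free position ortho to the phenol, and holds the salicyl alcohol as cyclic boronate 3 until diol exchange releases it.

**Step 3**
Reactants: 5 ethyl 2-methyl-3-oxobutanoate
Product: 6 ethyl 4-bromo-2-methyl-3-oxobutanoate
Conditions: Br2 (1.0 equiv), CHCl3, 0 °C, then rt overnight with the HBr retained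
Reagents that add atoms: bromine, BrBr
Why: Acid-catalysed ketone α-bromination, in which the kinetic 2-bromide is isomerised by the liberated HBr to the more stable terminal 4-bromide (the classical entry to 3-methyltetronic acid).

**Step 4**
Reactants: 4 methyl 2-hydroxy-3-(hydroxymethyl)-4-methoxy-6-methylbenzoate; 6 ethyl 4-bromo-2-methyl-3-oxobutanoate
Product: 7 methyl 2-[(4-ethoxy-3-methyl-2,4-dioxobutyl)oxy]-3-(hydroxymethyl)-4-methoxy-6-methylbenzoate (epimerisable side-chain centre, racemic)
Conditions: K2CO3 (1.5 equiv), acetone, rt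
Reagents that add atoms: none
Why: Williamson etherification on an α-bromoketone, in which carbonate deprotonates the phenol but neither the benzylic alcohol nor appreciably the less acidic α-methyl keto ester, and room temperature avoids Dieckmann closure onto the ring A ester.

**Step 5**
Reactants: 8 3,3-diethoxyprop-1-yne
Product: 10 trimethylsilyl 4,4-diethoxybut-2-ynoate, via lithium carboxylate 9 (not isolated)
Conditions: n-BuLi, THF, −78 °C; CO2 (dry gas); Me3SiCl, −78 °C to rt; filter under N2, bulb-to-bulb distillation
Reagents that add atoms: carbon dioxide, O=C=O; chlorotrimethylsilane, C[Si](C)(C)Cl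
Why: Carboxylation of an alkynyllithium followed by O-silylation gives an ynoate whose ester falls off with water, so the acid needed for ring D appears without a separate deprotection.

**Step 6 (key step)**
Reactants: 7 methyl 2-[(4-ethoxy-3-methyl-2,4-dioxobutyl)oxy]-3-(hydroxymethyl)-4-methoxy-6-methylbenzoate; 10 trimethylsilyl 4,4-diethoxybut-2-ynoate
Product: 14 methyl 3-(hydroxymethyl)-4-methoxy-6-methyl-2-[(3,5,7-trihydroxy-6-methyl-1-oxo-1,3-dihydro-2-benzofuran-4-yl)oxy]benzoate (racemic lactol), via bis(silyloxy)diene 11 (not isolated), via cycloadduct 12 (not isolated), via silylated arene 13 (not isolated)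
Conditions: Me3SiOTf (3.3 equiv), Et3N (3.6 equiv), PhMe, 0 °C to rt; cannulate off the Et3NH·OTf layer; 10 (1.5 equiv), 110 °C, sealed tube, 24 h; then THF/H2O/AcOH 4:1:1, rt
Reagents that add atoms: water, O
Why: Soft double enolisation gives the Chan-type diene 11, whose nucleophilic aryloxy-bearing terminus bonds to the β-carbon of ynoate 10 in a Diels–Alder cycloaromatisation (known for such dienes with acetylenic esters); cycloadduct 12 can aromatise only by losing EtOSiMe3 because its sole ring hydrogen sits on the ArO-bearing carbon, and aqueous acid then strips the silyl groups of 13 so the freed ortho-carboxylic acid assists acetal hydrolysis and closes the hydroxy-lactone, giving benzene ring B and lactone ring D in one operation with the hindered diaryl ether already in place and the lactol centre formed racemic at this stage.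

**Step 7**
Reactants: 14 methyl 3-(hydroxymethyl)-4-methoxy-6-methyl-2-[(3,5,7-trihydroxy-6-methyl-1-oxo-1,3-dihydro-2-benzofuran-4-yl)oxy]benzoate
Product: 15 3-(hydroxymethyl)-4-methoxy-6-methyl-2-[(3,5,7-trihydroxy-6-methyl-1-oxo-1,3-dihydro-2-benzofuran-4-yl)oxy]benzoic acid (racemic lactol)
Conditions: LiOH·H2O (8 equiv), degassed THF/H2O 1:1, 45 °C; then 1 M HCl to pH 2, 0 °C
Reagents that add atoms: lithium hydroxide, [Li+].[OH-]
Why: Saponification of the normally sluggish di-ortho-substituted ring A ester is made mild by neighbouring-group participation of the adjacent ring B phenoxide (a transient depsidone that hydroxide reopens), while ring D only opens to the formyl carboxylate and recloses to the racemic lactol on acidification.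

**Step 8**
Reactants: 15 3-(hydroxymethyl)-4-methoxy-6-methyl-2-[(3,5,7-trihydroxy-6-methyl-1-oxo-1,3-dihydro-2-benzofuran-4-yl)oxy]benzoic acid
Product: 17 [(1R)-4-hydroxy-10-methoxy-5,8-dimethyl-3,7-dioxo-1-(propanoyloxy)-1,3-dihydro-7H-isobenzofuro[4,5-b][1,4]benzodioxepin-11-yl]methyl propanoate, via racemic depsidone lactol 16 (not isolated)
Conditions: DCC (1.1 equiv), CH2Cl2 (0.005 M), 0 °C to rt; concentrate to 0.1 M; 2-phenyl-2,3-dihydroimidazo[2,1-b][1,3]benzothiazole [benzotetramisole, BTM, 10 mol %, with the enantiomer chosen for the (R)-ester], (EtCO)2O (2.3 equiv), i-Pr2NEt (2.5 equiv), −20 °C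
Reagents that add atoms: propionic anhydride, CCC(=O)OC(=O)CC
Why: Carbodiimide (Steglich-type) lactonisation closes ring C because the ring A acid is the only free carboxyl (the ring D acid is masked as its lactol) and the neighbouring phenol is the only nucleophile within reach, after which an acylative dynamic kinetic resolution sets the stereocentre: i-Pr2NEt racemises 16 through the open formyl carboxylate while the chiral acyl-isothiouronium from the chosen BTM enantiomer propionylates the (R)-lactol faster (aryl π–cation stacking as with 1-arylalkanols), the primary alcohol being esterified alongside and the chelated phenol staying free.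

**Step 9**
Reactants: 17 [(1R)-4-hydroxy-10-methoxy-5,8-dimethyl-3,7-dioxo-1-(propanoyloxy)-1,3-dihydro-7H-isobenzofuro[4,5-b][1,4]benzodioxepin-11-yl]methyl propanoate
Product: 18 (1R)-1,4-dihydroxy-11-(hydroxymethyl)-10-methoxy-5,8-dimethyl-1H,7H-isobenzofuro[4,5-b][1,4]benzodioxepine-3,7-dione (target; (R)-cryptostictic acid)
Conditions: immobilised Candida antarctica lipase B, water-saturated MTBE, 20 °C; filter, wash with cold water, concentrate below 20 °C, crystallise
Reagents that add atoms: none
Why: Lipase-catalysed ester hydrolysis cleaves only acyl–oxygen bonds, so the C–O bond at the stereocentre is untouched (retention), the (R)-ester is the Kazlauskas-matched enantiomer so residual (S)-ester is left behind, and the weakly acidic base-free medium keeps the freed lactol from opening to the carboxylate that would racemise it.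

## Compound list
1 | methyl 2,4-dihydroxy-6-methylbenzoate | COC(=O)c1c(C)cc(O)cc1O | starting material
2 | methyl 2-hydroxy-4-methoxy-6-methylbenzoate | COC(=O)c1c(C)cc(OC)cc1O | intermediate
3 | methyl 5-methoxy-7-methyl-2-phenyl-4H-1,3,2-benzodioxaborinine-8-carboxylate | COC(=O)c1c(C)cc(OC)c2COB(c3ccccc3)Oc12 | intermediate (not isolated)
4 | methyl 2-hydroxy-3-(hydroxymethyl)-4-methoxy-6-methylbenzoate | COC(=O)c1c(C)cc(OC)c(CO)c1O | intermediate
5 | ethyl 2-methyl-3-oxobutanoate | CCOC(=O)C(C)C(C)=O | starting material
6 | ethyl 4-bromo-2-methyl-3-oxobutanoate | CCOC(=O)C(C)C(=O)CBr | intermediate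
7 | methyl 2-[(4-ethoxy-3-methyl-2,4-dioxobutyl)oxy]-3-(hydroxymethyl)-4-methoxy-6-methylbenzoate | CCOC(=O)C(C)C(=O)COc1c(CO)c(OC)cc(C)c1C(=O)OC | intermediate
8 | 3,3-diethoxyprop-1-yne | C#CC(OCC)OCC | starting material
9 | lithium 4,4-diethoxybut-2-ynoate | [Li+].[O-]C(=O)C#CC(OCC)OCC | intermediate (not isolated)
10 | trimethylsilyl 4,4-diethoxybut-2-ynoate | CCOC(OCC)C#CC(=O)O[Si](C)(C)C | intermediate
11 | methyl 2-{[(1Z)-4-ethoxy-3-methyl-2,4-bis(trimethylsilyloxy)buta-1,3-dien-1-yl]oxy}-4-methoxy-6-methyl-3-[(trimethylsilyloxy)methyl]benzoate | COC(=O)c1c(C)cc(OC)c(CO[Si](C)(C)C)c1O/C=C(\O[Si](C)(C)C)C(C)=C(OCC)O[Si](C)(C)C | intermediate (not isolated)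
12 | cyclohexa-1,4-diene cycloadduct of 11 and 10 (diastereomer mixture) | COC(=O)c1c(C)cc(OC)c(CO[Si](C)(C)C)c1OC1C(O[Si](C)(C)C)=C(C)C(OCC)(O[Si](C)(C)C)C(C(=O)O[Si](C)(C)C)=C1C(OCC)OCC | intermediate (not isolated)
13 | methyl 2-{2-(diethoxymethyl)-4-hydroxy-5-methyl-6-(trimethylsilyloxy)-3-[(trimethylsilyloxy)carbonyl]phenoxy}-4-methoxy-6-methyl-3-[(trimethylsilyloxy)methyl]benzoate | COC(=O)c1c(C)cc(OC)c(CO[Si](C)(C)C)c1Oc1c(O[Si](C)(C)C)c(C)c(O)c(C(=O)O[Si](C)(C)C)c1C(OCC)OCC | intermediate (not isolated)
14 | methyl 3-(hydroxymethyl)-4-methoxy-6-methyl-2-[(3,5,7-trihydroxy-6-methyl-1-oxo-1,3-dihydro-2-benzofuran-4-yl)oxy]benzoate, racemic | COC(=O)c1c(C)cc(OC)c(CO)c1Oc1c(O)c(C)c(O)c2c1C(O)OC2=O | intermediate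
15 | 3-(hydroxymethyl)-4-methoxy-6-methyl-2-[(3,5,7-trihydroxy-6-methyl-1-oxo-1,3-dihydro-2-benzofuran-4-yl)oxy]benzoic acid, racemic | OC(=O)c1c(C)cc(OC)c(CO)c1Oc1c(O)c(C)c(O)c2c1C(O)OC2=O | intermediate
16 | racemic 1,4-dihydroxy-11-(hydroxymethyl)-10-methoxy-5,8-dimethyl-1H,7H-isobenzofuro[4,5-b][1,4]benzodioxepine-3,7-dione | COc1cc(C)c2c(c1CO)Oc1c(c(C)c(O)c3c1C(O)OC3=O)OC2=O | intermediate (not isolated)
17 | [(1R)-4-hydroxy-10-methoxy-5,8-dimethyl-3,7-dioxo-1-(propanoyloxy)-1,3-dihydro-7H-isobenzofuro[4,5-b][1,4]benzodioxepin-11-yl]methyl propanoate | COc1cc(C)c2c(c1COC(=O)CC)Oc1c(c(C)c(O)c3c1[C@H](OC(=O)CC)OC3=O)OC2=O | intermediate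
18 | (1R)-1,4-dihydroxy-11-(hydroxymethyl)-10-methoxy-5,8-dimethyl-1H,7H-isobenzofuro[4,5-b][1,4]benzodioxepine-3,7-dione | COc1cc(C)c2c(c1CO)Oc1c(c(C)c(O)c3c1[C@H](O)OC3=O)OC2=O | target

## Step count and risks
Total step count: 9. Longest linear sequence: 7 (steps 1, 2, 4, 6, 7, 8, 9).

**Step 6.** The diene is tetrasubstituted and carries a bulky aryloxy group at the reacting terminus. The ynoate is activated by only one ester, so cycloaddition may be slower than diene decay. The fallback replaces the pericyclic route with an anionic Michael–Dieckmann benzannulation; it sets out from 7 (with 8) and rejoins the route at 15. Compound 8 is lithiated and quenched with ethyl chloroformate to give ethyl 4,4-diethoxybut-2-ynoate F1. Compound 7 is converted with LDA (3.2 equiv, THF, −78 °C) into its alkoxide/1,3-dicarbonyl dianion, and the γ-carbanion adds to F1. The resulting allenolate closes onto the ethyl ester and tautomerises to methyl 2-[2-(diethoxymethyl)-3-(ethoxycarbonyl)-4,6-dihydroxy-5-methylphenoxy]-3-(hydroxymethyl)-4-methoxy-6-methylbenzoate F2. Aqueous acetic acid unmasks methyl 2-[3-(ethoxycarbonyl)-2-formyl-4,6-dihydroxy-5-methylphenoxy]-3-(hydroxymethyl)-4-methoxy-6-methylbenzoate F3. Both esters of F3 are then cleaved by LiOH (formyl- and phenoxide-assisted), and acidification gives 15.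

**Step 8.** The small-molecule catalyst may discriminate poorly on this crowded lactol, or the background acylation may erode the ee. The fallback is an enzymatic second-order asymmetric transformation; it sets out from 16 (isolated after the DCC stage) and rejoins the route at 18. Burkholderia cepacia lipase and vinyl acetate in toluene, with a trace of Et3N to keep the lactol racemising, acetylate the (R)-lactol and the primary alcohol. This gives [(1R)-1-(acetyloxy)-4-hydroxy-10-methoxy-5,8-dimethyl-3,7-dioxo-1,3-dihydro-7H-isobenzofuro[4,5-b][1,4]benzodioxepin-11-yl]methyl acetate F4, which is hydrolysed under the step 9 conditions to 18.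

**Step 9.** The lipase may reject the bulky lactol ester, or the freed lactol may racemise before isolation. The fallback drops the ester detour altogether; it sets out from 16 and rejoins the route at 18. Racemic 16 is resolved by preparative chiral supercritical-fluid chromatography (CO2/MeOH with 0.1 % formic acid, column at 5 °C). The (R)-fraction is collected cold and crystallised at once. The (S)-fraction is racemised with a catalytic amount of i-Pr2NEt and re-injected. This fallback makes no new compound (F0).

## Further compounds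
F1 | step 6 | ethyl 4,4-diethoxybut-2-ynoate | CCOC(=O)C#CC(OCC)OCC
F2 | step 6 | methyl 2-[2-(diethoxymethyl)-3-(ethoxycarbonyl)-4,6-dihydroxy-5-methylphenoxy]-3-(hydroxymethyl)-4-methoxy-6-methylbenzoate | COC(=O)c1c(C)cc(OC)c(CO)c1Oc1c(O)c(C)c(O)c(C(=O)OCC)c1C(OCC)OCC
F3 | step 6 | methyl 2-[3-(ethoxycarbonyl)-2-formyl-4,6-dihydroxy-5-methylphenoxy]-3-(hydroxymethyl)-4-methoxy-6-methylbenzoate | COC(=O)c1c(C)cc(OC)c(CO)c1Oc1c(O)c(C)c(O)c(C(=O)OCC)c1C=O
F4 | step 8 | [(1R)-1-(acetyloxy)-4-hydroxy-10-methoxy-5,8-dimethyl-3,7-dioxo-1,3-dihydro-7H-isobenzofuro[4,5-b][1,4]benzodioxepin-11-yl]methyl acetate | COc1cc(C)c2c(c1COC(C)=O)Oc1c(c(C)c(O)c3c1[C@H](OC(C)=O)OC3=O)OC2=O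
F0 | step 9 | none | none
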